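**Retrosynthetic overview**

1. Skeletal locants: cyclopentene C3(Et)=C4–C5(Me)–C6–C11; cyclohexene C6–C7(Me)=C8–C9(Et, styryl)–C10(Me, CO2H)–C11; the rings are trans-fused at C6–C11. Last stage: the acid from its methyl ester; the C9 styryl group and the C7=C8 bond from a Carroll [3,3] shift of a C7 tertiary allylic alcohol, itself from methyl addition to a C7 enone.
2. Cyclohexene (second ring): kinetic intramolecular aldol closure C8–C9 and dehydration of a 1,5-diketone held on the finished cyclopentene, so that the trans fusion is inherited.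
3. Cyclopentene (first ring): C5–C6 by intramolecular enolate alkylation. Enabling feature: C6 is α to C7, the methyl-bearing sp2 carbon of the cyclohexene, which can be carried as an acetyl carbonyl, and C5 is the methyl-bearing carbon allylic to the ring C3=C4 bond; a C6 ketone enolate and a (Z)-allylic C5 sulfonate therefore face each other across C11–C3=C4 for 5-exo-tet closure.
4. Acyclic precursor: C10–C11 by catalytic asymmetric Michael addition of methyl 2-methyl-3-oxopentanoate to a (3E,5Z)-dienone; the dienone by Heck coupling of but-3-en-2-one with a (Z)-alkenyl iodide made from (S)-hex-3-yn-2-ol.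
5. Ring order: cyclopentene (step 8), then cyclohexene (step 9).

Key step: step 8

Remark: in step 5 whichever pseudo-enantiomer of the cinchona catalyst delivers the adduct as drawn (C10 R, C11 R) is used. Locants C3–C11 in the text are the skeletal locants of the overview; the systematic names carry their own numbering.

**Route**

Step 1
Reactants: 1 hex-3-yn-2-one
Product: 2 (2S)-hex-3-yn-2-ol
Conditions: RuCl[(S,S)-TsDPEN](p-cymene) (0.5 mol %), KOH (1 mol %), i-PrOH, 25 °C
Reagents that add atoms: none
Why: Asymmetric transfer hydrogenation of an alkynyl ketone (Noyori type), in which the chiral ruthenium hydride/amine pair tells the slim alkynyl flank from the methyl flank and should deliver hydride to one carbonyl face, giving the (S)-carbinol that later becomes C5.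

Step 2
Reactants: 2 (2S)-hex-3-yn-2-ol
Product: 4 (2S,3Z)-4-iodohex-3-en-2-ol, via cyclic alkenylaluminate 3 (not isolated)
Conditions: Red-Al (NaAlH2(OCH2CH2OMe)2), THF, 0 to 23 °C; then I2, THF, −78 °C
Reagents that add atoms: iodine, II
Why: Hydroxyl-directed trans-hydroalumination of a propargylic alcohol, in which the alkoxyaluminate delivers hydride to the alkyne carbon next to the carbinol to give the five-membered alkenylaluminate 3, followed by iodinolysis of the C–Al bond with retention, should place iodine on the ethyl-bearing carbon cis to the carbinol carbon ((Z)-alkene) without touching the carbinol centre.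

Step 3
Reactants: 4 (2S,3Z)-4-iodohex-3-en-2-ol
Product: 5 tert-butyl{[(2S,3Z)-4-iodohex-3-en-2-yl]oxy}dimethylsilane
Conditions: TBSCl, imidazole, DMF, 23 °C
Reagents that add atoms: tert-butyldimethylsilyl chloride, CC(C)(C)[Si](C)(C)Cl
Why: Standard silylation of a secondary alcohol; the silyl ether keeps the (Z)-γ-oxygenated dienone of the next steps from closing by oxa-Michael addition and should survive the palladium and amine catalysis.

Step 4
Reactants: 5 tert-butyl{[(2S,3Z)-4-iodohex-3-en-2-yl]oxy}dimethylsilane; 6 but-3-en-2-one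
Product: 7 (3E,5Z,7S)-7-{[tert-butyl(dimethyl)silyl]oxy}-5-ethylocta-3,5-dien-2-one
Conditions: Pd(OAc)2 (5 mol %), n-Bu4NCl, NaHCO3, DMF, 40 °C
Reagents that add atoms: none
Why: Heck reaction of an alkenyl iodide with an enone under ligand-free phase-transfer conditions, in which syn-insertion and syn-β-hydride elimination should give the (E)-enone while the (Z)-trisubstituted alkene is carried over unchanged from the iodide.

Step 5
Reactants: 7 (3E,5Z,7S)-7-{[tert-butyl(dimethyl)silyl]oxy}-5-ethylocta-3,5-dien-2-one; 8 methyl 2-methyl-3-oxopentanoate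
Product: 9 methyl (2R)-2-[(4R,5Z,7S)-7-{[tert-butyl(dimethyl)silyl]oxy}-5-ethyl-2-oxooct-5-en-4-yl]-2-methyl-3-oxopentanoate
Conditions: 9-O-(9-phenanthryl)cupreine or 9-O-(9-phenanthryl)cupreidine (10 mol %, pseudo-enantiomer chosen for the configuration of 9), CH2Cl2, 23 °C
Reagents that add atoms: none
Why: Michael addition of an α-substituted β-keto ester to an enone under bifunctional cinchona catalysis (the quinuclidine pairs with the enolate, the 6′-hydroxyl binds the enone carbonyl), which should attack C11 in the 1,4-sense and set the quaternary C10 and the tertiary C11 in one event under catalyst control.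

Step 6
Reactants: 9 methyl (2R)-2-[(4R,5Z,7S)-7-{[tert-butyl(dimethyl)silyl]oxy}-5-ethyl-2-oxooct-5-en-4-yl]-2-methyl-3-oxopentanoate
Product: 10 methyl (2R)-2-[(4R,5Z,7S)-5-ethyl-7-hydroxy-2-oxooct-5-en-4-yl]-2-methyl-3-oxopentanoate
Conditions: HF·pyridine, pyridine, THF, 0 °C
Reagents that add atoms: none
Why: Fluoride cleavage of a secondary silyl ether in a buffered, weakly acidic medium that should neither enolise the 1,5-diketone nor reverse the Michael addition, and that touches no stereocentre.

Step 7
Reactants: 10 methyl (2R)-2-[(4R,5Z,7S)-5-ethyl-7-hydroxy-2-oxooct-5-en-4-yl]-2-methyl-3-oxopentanoate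
Product: 11 methyl (2R)-2-[(4R,5Z,7S)-5-ethyl-7-(methanesulfonyloxy)-2-oxooct-5-en-4-yl]-2-methyl-3-oxopentanoate
Conditions: MsCl, Et3N, CH2Cl2, −30 °C
Reagents that add atoms: methanesulfonyl chloride, CS(=O)(=O)Cl
Why: O-Sulfonylation with retention at C5; the (Z)-allylic mesylate is taken on cold and unpurified because it can ionise.

Step 8
Reactants: 11 methyl (2R)-2-[(4R,5Z,7S)-5-ethyl-7-(methanesulfonyloxy)-2-oxooct-5-en-4-yl]-2-methyl-3-oxopentanoate
Product: 12 methyl (2R)-2-[(1R,4R,5S)-5-acetyl-2-ethyl-4-methylcyclopent-2-en-1-yl]-2-methyl-3-oxopentanoate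
Conditions: KOt-Bu (1.05 equiv), THF, −40 to 0 °C
Reagents that add atoms: none
Why: Potassium tert-butoxide reversibly enolises the methyl ketone, and the C6 enolate displaces the (Z)-allylic mesylate at C5 in an intramolecular SN2 alkylation that forms the C5–C6 bond. The closest known reaction type is the cyclopent-3-ene synthesis from active-methylene compounds and (Z)-1,4-dielectrophilic but-2-enes, whose second stage is the same enolate closure across a cis alkene. The cyclopentene closes in the 5-(enolexo)-exo-tet mode. C5 is set by inversion of the (S)-carbinol centre laid down in step 1, C6 is set under thermodynamic control because the acetyl-bearing carbon epimerises through the enolate and should settle anti to both the C5 methyl group and the C11 substituent, and C10 and C11 pass through unchanged. The step needs C-alkylation at C6 to win over aldol addition of the C8 enolate, over SN2′ attack at C3 and over retro-Michael loss of the β-keto ester; the (Z)-geometry of C3=C4 holds C5 within reach of C6, C3 is fully substituted, the neopentyl-like C9 ketone is a poor and reversible aldol acceptor at low temperature, and the ring closure is irreversible and should be fast below 0 °C.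

Step 9
Reactants: 12 methyl (2R)-2-[(1R,4R,5S)-5-acetyl-2-ethyl-4-methylcyclopent-2-en-1-yl]-2-methyl-3-oxopentanoate
Product: 14 methyl (1S,5R,6R,9R)-4,7-diethyl-5,9-dimethyl-2-oxobicyclo[4.3.0]nona-3,7-diene-5-carboxylate, via lithium aldolate 13 (not isolated)
Conditions: LDA (1.05 equiv), THF, −78 °C; then SOCl2, pyridine, −78 to 0 °C
Reagents that add atoms: none
Why: Kinetic deprotonation of the acetyl methyl group (C8) avoids enolisation towards C6, the enolate should add to the C9 ketone in a 6-(enolexo)-exo-trig aldol closure across the trans-disposed arms so that the trans ring fusion is inherited from 12, and the tertiary aldolate is dehydrated in the same flask through its chlorosulfite by loss of the acidic C8 proton to give the conjugated enone.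

Step 10
Reactants: 14 methyl (1S,5R,6R,9R)-4,7-diethyl-5,9-dimethyl-2-oxobicyclo[4.3.0]nona-3,7-diene-5-carboxylate
Product: 15 methyl (1S,2S,5R,6R,9R)-4,7-diethyl-2-hydroxy-2,5,9-trimethylbicyclo[4.3.0]nona-3,7-diene-5-carboxylate
Conditions: MeTi(Oi-Pr)3 (2 equiv), THF, −20 to 23 °C
Reagents that add atoms: methyltitanium triisopropoxide, C[Ti](OC(C)C)(OC(C)C)OC(C)C
Why: 1,2-Addition of the bulky methyltitanium reagent to the enone carbonyl along the equatorial trajectory (the face of H6), as known for this reagent with cyclohexanones, should put the methyl group syn to H6 and the C7 hydroxyl axial on the opposite face, while the shielded ester is left alone.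

Step 11
Reactants: 15 methyl (1S,2S,5R,6R,9R)-4,7-diethyl-2-hydroxy-2,5,9-trimethylbicyclo[4.3.0]nona-3,7-diene-5-carboxylate; 16 ethyl 3-oxo-3-phenylpropanoate
Product: 19 methyl (1S,4S,5R,6R,9R)-4,7-diethyl-2,5,9-trimethyl-4-(2-oxo-2-phenylethyl)bicyclo[4.3.0]nona-2,7-diene-5-carboxylate, via benzoylacetate ester 17 (not isolated), via β-keto acid 18 (not isolated)
Conditions: Al(Oi-Pr)3 (10 mol %), o-xylene, 150 °C, ethanol distilled off
Reagents that add atoms: none
Why: Carroll rearrangement, in which acyl transfer gives the tertiary allylic β-keto ester 17, the suprafacial [3,3] shift of its enol should deliver the carbon substituent to C9 on the face of the axial C7–O bond (anti to the axial C10 methyl group) while the alkene moves to C7=C8, and the β-keto acid 18 loses CO2.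

Step 12
Reactants: 19 methyl (1S,4S,5R,6R,9R)-4,7-diethyl-2,5,9-trimethyl-4-(2-oxo-2-phenylethyl)bicyclo[4.3.0]nona-2,7-diene-5-carboxylate
Product: 20 methyl (1S,4S,5R,6R,9R)-4,7-diethyl-4-(2-hydroxy-2-phenylethyl)-2,5,9-trimethylbicyclo[4.3.0]nona-2,7-diene-5-carboxylate (both carbinol epimers)
Conditions: NaBH4, MeOH, 0 °C
Reagents that add atoms: none
Why: Chemoselective hydride reduction of the aryl ketone, which should leave the α-quaternary methyl ester and the alkenes untouched; the configuration of the new carbinol is of no consequence because it is removed in the next step.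

Step 13
Reactants: 20 methyl (1S,4S,5R,6R,9R)-4,7-diethyl-4-(2-hydroxy-2-phenylethyl)-2,5,9-trimethylbicyclo[4.3.0]nona-2,7-diene-5-carboxylate
Product: 21 methyl (1S,4S,5R,6R,9R)-4,7-diethyl-2,5,9-trimethyl-4-[(E)-2-phenylethenyl]bicyclo[4.3.0]nona-2,7-diene-5-carboxylate
Conditions: Burgess reagent, benzene, 60 °C
Reagents that add atoms: none
Why: Syn-elimination of the sulfamate ester of the benzylic alcohol, whose only β-hydrogens sit on the CH2 next to the quaternary C9, should give the conjugated styrene with the (E)-geometry favoured by the bulky C9 substituent.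

Step 14
Reactants: 21 methyl (1S,4S,5R,6R,9R)-4,7-diethyl-2,5,9-trimethyl-4-[(E)-2-phenylethenyl]bicyclo[4.3.0]nona-2,7-diene-5-carboxylate
Product: 22 24-nor-spiculoic acid B, (1S,4S,5R,6R,9R)-4,7-diethyl-2,5,9-trimethyl-4-[(E)-2-phenylethenyl]bicyclo[4.3.0]nona-2,7-diene-5-carboxylic acid
Conditions: n-PrSLi, HMPA, 23 °C; then 1 M HCl
Reagents that add atoms: none
Why: SN2 demethylation by thiolate at the ester methyl carbon bypasses the shielded acyl carbon of the α-quaternary ester and should free the acid without touching any stereocentre or alkene.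

**Compound list**

1 | hex-3-yn-2-one | CCC#CC(C)=O | starting material
2 | (2S)-hex-3-yn-2-ol | CCC#C[C@H](C)O | intermediate
3 | sodium (5S)-3-ethyl-2,2-bis(2-methoxyethoxy)-5-methyl-2,5-dihydro-1,2-oxaluminol-2-uide (cyclic alkenylaluminate) | CCC1=C[C@H](C)O[Al-]1(OCCOC)OCCOC.[Na+] | intermediate
4 | (2S,3Z)-4-iodohex-3-en-2-ol | CC/C(I)=C/[C@H](C)O | intermediate
5 | tert-butyl{[(2S,3Z)-4-iodohex-3-en-2-yl]oxy}dimethylsilane | CC/C(I)=C/[C@H](C)O[Si](C)(C)C(C)(C)C | intermediate
6 | but-3-en-2-one | CC(=O)C=C | starting material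
7 | (3E,5Z,7S)-7-{[tert-butyl(dimethyl)silyl]oxy}-5-ethylocta-3,5-dien-2-one | CC(=O)/C=C/C(CC)=C\[C@H](C)O[Si](C)(C)C(C)(C)C | intermediate
8 | methyl 2-methyl-3-oxopentanoate (racemic) | CCC(=O)C(C)C(=O)OC | starting material
9 | methyl (2R)-2-[(4R,5Z,7S)-7-{[tert-butyl(dimethyl)silyl]oxy}-5-ethyl-2-oxooct-5-en-4-yl]-2-methyl-3-oxopentanoate | CC(=O)C[C@H](/C(CC)=C\[C@H](C)O[Si](C)(C)C(C)(C)C)[C@@](C)(C(=O)OC)C(=O)CC | intermediate
10 | methyl (2R)-2-[(4R,5Z,7S)-5-ethyl-7-hydroxy-2-oxooct-5-en-4-yl]-2-methyl-3-oxopentanoate | CC(=O)C[C@H](/C(CC)=C\[C@H](C)O)[C@@](C)(C(=O)OC)C(=O)CC | intermediate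
11 | methyl (2R)-2-[(4R,5Z,7S)-5-ethyl-7-(methanesulfonyloxy)-2-oxooct-5-en-4-yl]-2-methyl-3-oxopentanoate | CC(=O)C[C@H](/C(CC)=C\[C@H](C)OS(C)(=O)=O)[C@@](C)(C(=O)OC)C(=O)CC | intermediate
12 | methyl (2R)-2-[(1R,4R,5S)-5-acetyl-2-ethyl-4-methylcyclopent-2-en-1-yl]-2-methyl-3-oxopentanoate (acetyl anti to both ring neighbours) | CCC1=C[C@@H](C)[C@H](C(C)=O)[C@H]1[C@@](C)(C(=O)OC)C(=O)CC | intermediate
13 | lithium alkoxide of methyl (1S,5R,6R,9R)-4,7-diethyl-4-hydroxy-5,9-dimethyl-2-oxobicyclo[4.3.0]non-7-ene-5-carboxylate (trans-fused aldolate, carbinol configuration not defined) | CCC1=C[C@@H](C)[C@@H]2C(=O)CC(CC)(O[Li])[C@](C)(C(=O)OC)[C@@H]12 | intermediate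
14 | methyl (1S,5R,6R,9R)-4,7-diethyl-5,9-dimethyl-2-oxobicyclo[4.3.0]nona-3,7-diene-5-carboxylate (trans-fused enone) | CCC1=C[C@@H](C)[C@@H]2C(=O)C=C(CC)[C@](C)(C(=O)OC)[C@@H]12 | intermediate
15 | methyl (1S,2S,5R,6R,9R)-4,7-diethyl-2-hydroxy-2,5,9-trimethylbicyclo[4.3.0]nona-3,7-diene-5-carboxylate (hydroxyl anti to H at C1) | CCC1=C[C@@H](C)[C@@H]2[C@](C)(O)C=C(CC)[C@](C)(C(=O)OC)[C@@H]12 | intermediate
16 | ethyl 3-oxo-3-phenylpropanoate (ethyl benzoylacetate) | CCOC(=O)CC(=O)c1ccccc1 | starting material
17 | 3-oxo-3-phenylpropanoate (benzoylacetate) ester of the tertiary alcohol 15 | CCC1=C[C@@H](C)[C@@H]2[C@](C)(OC(=O)CC(=O)c3ccccc3)C=C(CC)[C@](C)(C(=O)OC)[C@@H]12 | intermediate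
18 | 2-[(1S,4R,5R,6R,9R)-4,7-diethyl-5-(methoxycarbonyl)-2,5,9-trimethylbicyclo[4.3.0]nona-2,7-dien-4-yl]-3-oxo-3-phenylpropanoic acid (α-carbon not defined) | CCC1=C[C@@H](C)[C@@H]2C(C)=C[C@@](C(C(=O)O)C(=O)c3ccccc3)(CC)[C@](C)(C(=O)OC)[C@@H]12 | intermediate
19 | methyl (1S,4S,5R,6R,9R)-4,7-diethyl-2,5,9-trimethyl-4-(2-oxo-2-phenylethyl)bicyclo[4.3.0]nona-2,7-diene-5-carboxylate | CCC1=C[C@@H](C)[C@@H]2C(C)=C[C@@](CC(=O)c3ccccc3)(CC)[C@](C)(C(=O)OC)[C@@H]12 | intermediate
20 | methyl (1S,4S,5R,6R,9R)-4,7-diethyl-4-(2-hydroxy-2-phenylethyl)-2,5,9-trimethylbicyclo[4.3.0]nona-2,7-diene-5-carboxylate (both carbinol epimers) | CCC1=C[C@@H](C)[C@@H]2C(C)=C[C@@](CC(O)c3ccccc3)(CC)[C@](C)(C(=O)OC)[C@@H]12 | intermediate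
21 | methyl (1S,4S,5R,6R,9R)-4,7-diethyl-2,5,9-trimethyl-4-[(E)-2-phenylethenyl]bicyclo[4.3.0]nona-2,7-diene-5-carboxylate | CCC1=C[C@@H](C)[C@@H]2C(C)=C[C@@](/C=C/c3ccccc3)(CC)[C@](C)(C(=O)OC)[C@@H]12 | intermediate
22 | 24-nor-spiculoic acid B, (1S,4S,5R,6R,9R)-4,7-diethyl-2,5,9-trimethyl-4-[(E)-2-phenylethenyl]bicyclo[4.3.0]nona-2,7-diene-5-carboxylic acid | CCC1=C[C@@H](C)[C@@H]2C(C)=C[C@@](/C=C/c3ccccc3)(CC)[C@](C)(C(=O)O)[C@@H]12 | target

**Step count and risks**

Total step count: 14. Longest linear sequence: 14 steps (1 to 22); compounds 6, 8 and 16 enter as bought.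

The three steps most likely to fail:

Step 5. The hindered enolate may add with poor facial control at its own prochiral carbon (C10), may attack the remote alkene carbon C4 in the 1,6-sense, or the adduct may revert.

Step 10. Delivery of the methyl group along the axial trajectory would put the C7 hydroxyl on the wrong face, and the following [3,3] shift would then build C9 with the opposite configuration. The fallback sets out from 14 and comes back at 21, so that steps 10 to 13 are not needed. Conjugate addition of the (E)-2-phenylethenyl cuprate (from (E)-2-phenylethenylmagnesium bromide and CuBr·SMe2, THF, −78 °C) to the enone should take place anti to the axial C10 methyl group and give the bromomagnesium C7 enolate of the C9 styryl ketone F1. This is trapped in the same flask with N-(5-chloropyridin-2-yl)bis(trifluoromethanesulfonyl)imide as the enol triflate methyl (1S,4S,5R,6R,9R)-4,7-diethyl-5,9-dimethyl-4-[(E)-2-phenylethenyl]-2-{[(trifluoromethyl)sulfonyl]oxy}bicyclo[4.3.0]nona-2,7-diene-5-carboxylate F2. Coupling with MeMgBr under Fe(acac)3 catalysis then gives 21.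

Step 11. Acyl transfer to the hindered tertiary alcohol may not take place, or the tertiary allylic ester may ionise and eliminate to a diene before it rearranges. The fallback sets out from 15 and comes back at 19. Eschenmoser–Claisen rearrangement with N,N-dimethylacetamide dimethyl acetal (xylene, 140 °C) needs neither an acylation nor a decarboxylation and should give, by the same suprafacial [3,3] shift, the amide methyl (1S,4S,5R,6R,9R)-4-[2-(dimethylamino)-2-oxoethyl]-4,7-diethyl-2,5,9-trimethylbicyclo[4.3.0]nona-2,7-diene-5-carboxylate F3. Phenyllithium (THF, −78 °C) then converts the amide into ketone 19.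

**Further compounds**

F1 | step 10 | bromomagnesium C7 enolate of the C9 styryl ketone | CCC1=C[C@@H](C)[C@@H]2C(O[Mg]Br)=C[C@@](/C=C/c3ccccc3)(CC)[C@](C)(C(=O)OC)[C@@H]12
F2 | step 10 | methyl (1S,4S,5R,6R,9R)-4,7-diethyl-5,9-dimethyl-4-[(E)-2-phenylethenyl]-2-{[(trifluoromethyl)sulfonyl]oxy}bicyclo[4.3.0]nona-2,7-diene-5-carboxylate | CCC1=C[C@@H](C)[C@@H]2C(OS(=O)(=O)C(F)(F)F)=C[C@@](/C=C/c3ccccc3)(CC)[C@](C)(C(=O)OC)[C@@H]12
F3 | step 11 | methyl (1S,4S,5R,6R,9R)-4-[2-(dimethylamino)-2-oxoethyl]-4,7-diethyl-2,5,9-trimethylbicyclo[4.3.0]nona-2,7-diene-5-carboxylate | CCC1=C[C@@H](C)[C@@H]2C(C)=C[C@@](CC(=O)N(C)C)(CC)[C@](C)(C(=O)OC)[C@@H]12
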